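Assumption: ring A is numbered C1 (CO2CH3), C2 (O-aryl), C3 (H), C4 (CH3), C5 (prenyl), C6 (OH) and ring B C1' (ether O), C2' (CH2OH), C4' and C6' (OCH3). This numbering is kept for every ring A intermediate, all chiral intermediates are racemic, and 2,4-dimethoxyphenol is taken to be a purchasable starting material.

## Analysis of the target

The target is a diaryl ether of two benzene rings with no stereocentre and no stereogenic double bond. Ring A is a pentasubstituted methyl salicylate: CO2CH3 at C1, the ether oxygen at C2, H at C3, CH3 at C4, the 3-methylbut-2-enyl (prenyl) group at C5 and a hydrogen-bonded OH at C6. Ring B is a 2-(hydroxymethyl)-4,6-dimethoxyphenyl group bound through its C1' oxygen to C2. The sensitive groups are the prenyl double bond next to a free phenol (acid closes a chroman, oxidants a chromene), the electron-rich benzylic alcohol of ring B and the methyl ester. Two things make the synthesis hard. The ether oxygen is flanked on ring A by the ester and on ring B by CH2OH and OCH3, and both rings are electron-rich, so an arene-arene etherification is unattractive. The prenyl group must go to C5 alone, whereas on a ring A phenol it would compete with C3 and with the phenol oxygen. The strategy rests on the position of C5 between C6 (oxygen) and C4 (methyl): in a 6-oxocyclohex-1-ene form of ring A, C5 is the alpha-prime carbon of a vinylogous ester and the only carbon that a carbonyl-bound amide base deprotonates. In the same ring C2 is the beta-carbon of an enone, so the hindered ether can be made by addition-elimination. The two sp3 centres that this ring carries (C4, C5) are transient and vanish on aromatization.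

## Retrosynthetic reasoning

17 to 16: the two O-Si bonds (phenol O6 and the ring B benzylic oxygen) are cut last. Both silyl groups fall to one fluoride treatment under nearly neutral conditions, so the ortho-prenyl phenol and the benzylic alcohol are exposed only at the end.

16 to 15 to 14: ring A of 16 is taken back to the cyclohexenone 14 by adding H at C4 and C5. The forward direction goes through the silyl dienol ether 15 with double bonds C6=C1 and C2=C3, made by removing a C3 proton. In 15 the only hydrogens allylic to the diene are the ring hydrogens at C4 and C5, so a hydride-abstracting quinone can only aromatize the ring. A leaving group at C5 was not chosen because its elimination could also run toward the prenyl CH2. The silyl group placed on O6 keeps the new phenol masked during the oxidation.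

14 to 12 + 13: the C5-CH2 bond is cut. This is the place to cut because in 12 the C5 protons are the only ones a lithium amide bound to the C6 carbonyl can reach, and ring A has no phenol oxygen and no nucleophilic C3 at this oxidation level. The forward reaction must form the C5 enolate kinetically and alkylate it once at carbon with 13. The stereocentre it creates is of no consequence.

12 to 11 + 4: the C2-O bond is cut. In 11, C2 is a vinylic carbon bearing chloride and activated by both the C6 ketone and the C1 ester, so the di-ortho-substituted phenoxide of 4 can add and expel chloride under mild base. This replaces a hindered arene coupling by a substitution at a vinylogous acid chloride.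

11 to 10 to 9: the C-Cl bond comes from the enol of the tricarbonyl compound 10, whose two ring carbonyls are interchanged by tautomerism, so only one chloride can form. The ring of 10 is opened at the bond between C1 and one flanking carbonyl carbon, which leads to the acyclic beta-keto diester 9. The forward Dieckmann closure places the ester carbon on C1 from the start, so no later carboxylation of ring A is needed.

9 to 6 to 5: 9 is cut between its ketone carbon and the adjacent CH2CO2CH3 unit, giving the half ester 6 and a malonate two-carbon unit. 6 comes from methanolysis of the symmetrical anhydride 5, which already holds the C4 methyl on the central carbon.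

4 to 3 to 2 to 1: the silyl ether of 4 is removed to give the diol 3, the CH2OH is traced to the aldehyde of 2, and the formyl group is cut from the single free ortho position of the phenol 1. Ring B is carried as the phenol with its benzylic oxygen silylated, so that only the phenoxide reacts in the etherification and nothing on ring B is acidic toward the amide base.

## Alternatives that were turned down

Alternative 1: ring B built by spiroannulation.
- Disconnection: C1'-C2' and C1'-C6' of ring B are cut, giving the ring A coumaranone A1 and the cross-conjugated diynone A2.
- Forward key step: the C2 carbanion of A1 adds twice in conjugate fashion to A2, the second addition being a 6-endo-dig closure, to give the spiro grisadienedione A3.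
- In its favour: the hindered ether C-O bond is already present in A1, so no etherification is needed, and ring B with its full substitution pattern is made in one step. On that point it is as strong as the chosen route.
- Against it: A1 contains ring A as a fully substituted arene with the prenyl group already between oxygen and methyl, so the C5 regiochemistry problem is moved upstream, not solved. A2 is a ketone of an alkynyl ether and is labile. After the key step the spiro ketone bond must be cleaved by an alkoxide, the freed C4' phenol methylated and two protecting groups removed.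
- Comparison: the chosen route is shorter after its key step and settles the C5 position by the mechanism of enolate formation.

Alternative 2: depside to diaryl ether by Smiles rearrangement.
- Disconnection: the O-C2 ether bond is traced to the ester bond of the depside A4.
- Forward key step: the ring B phenoxide of A4 attacks ring A at C2 in an ipso addition-elimination through a six-membered spirocyclic stage and releases the ring B carboxylate, giving the acid A5.
- In its favour: the ester of A4 is easy to make even between hindered partners, and the ether bond then forms intramolecularly. That is a real advantage for a di-ortho-substituted ether and matches the chosen route on that point.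
- Against it: the ipso carbon of ring A is activated by one ortho ester only and deactivated by an alkoxy, a methyl and a prenyl group, so the anionic adduct is poorly stabilized. A4 again needs a prenylated ring A arene with two differentiated phenols. In A5 a carboxylic acid must be reduced next to a methyl ester and a trisubstituted alkene, and an acetal must be removed with acid beside the prenyl group.
- Comparison: the chosen route makes the same ether bond at a non-aromatic, doubly activated carbon and carries the benzylic carbon at the alcohol oxidation level throughout.

Alternative 3: Danheiser benzannulation of ring A.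
- Disconnection: C1-C6, C2-C3 and C5-C6 of ring A are cut, giving the cyclobutenone A6 and the ring B aryl ethynyl ether A7.
- Forward key step: thermal four-electron ring opening of A6, [2+2] addition to A7, a second ring opening and a six-electron ring closure give the phenol A8.
- In its favour: ring A is assembled with complete regiocontrol and the prenyl and methyl groups arrive already in place. It is more convergent than the chosen route.
- Against it: A8 lacks the C1 carbon, so the ester must be introduced later between two oxygen substituents by a directed metalation that needs phenol protection and competes with benzylic metalation. A6 and A7 are strained or specialized compounds that each need several steps, and the ethynyl ether of a di-ortho-substituted phenol is not easy to make.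
- Comparison: the chosen route uses ordinary carbonyl chemistry from bulk starting materials and carries the C1 ester from the first ring-forming step.

Key step: step 9

## Route

Step 1
Reactants: 1 2,4-dimethoxyphenol
Product: 2 2-hydroxy-3,5-dimethoxybenzaldehyde
Conditions: MgCl2, Et3N, (CH2O)n, MeCN, reflux; aq HCl
Reagents that add atoms: paraformaldehyde (formaldehyde), C=O
Why: Magnesium-mediated ortho-formylation (Casnati-Skattebol): the magnesium phenoxide delivers formaldehyde to the only free ortho position and a second formaldehyde oxidizes the benzylic alkoxide by hydride transfer, so the aldehyde should form at C6 of 1 only.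

Step 2
Reactants: 2 2-hydroxy-3,5-dimethoxybenzaldehyde
Product: 3 2-(hydroxymethyl)-4,6-dimethoxyphenol
Conditions: NaBH4, MeOH, 0 °C; aq NH4Cl
Reagents that add atoms: none
Why: Borohydride reduction of an aryl aldehyde; the ethers and the phenol are inert, and a nearly neutral work-up avoids ionization of the salicyl alcohol.

Step 3
Reactants: 3 2-(hydroxymethyl)-4,6-dimethoxyphenol
Product: 4 2-({[tert-butyl(dimethyl)silyl]oxy}methyl)-4,6-dimethoxyphenol
Conditions: TBSCl (1.05 equiv), imidazole, CH2Cl2, 0 °C
Reagents that add atoms: tert-butyldimethylsilyl chloride, CC(C)(C)[Si](C)(C)Cl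
Why: Chemoselective silylation: the primary benzylic hydroxyl should react faster than the di-ortho-substituted, hydrogen-bonded phenol, and an aryl silyl ether, if formed, is the more labile one and is lost on work-up.

Step 4
Reactants: 5 3-methylglutaric anhydride
Product: 6 5-methoxy-3-methyl-5-oxopentanoic acid (racemic)
Conditions: MeOH, reflux
Reagents that add atoms: methanol, CO
Why: Alcoholysis of a cyclic anhydride; the two carbonyls of the symmetrical anhydride are enantiotopic, so one constitutional half ester results as a racemate.

Step 5
Reactants: 6 5-methoxy-3-methyl-5-oxopentanoic acid (racemic)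
Product: 9 dimethyl 5-methyl-3-oxoheptanedioate (racemic), via acyl imidazolide 7 (not isolated), via acylmalonic half ester 8 (not isolated)
Conditions: CDI, THF, rt; then KO2CCH2CO2Me, MgCl2, Et3N, MeCN, rt; aq HCl
Reagents that add atoms: potassium methyl malonate, COC(=O)CC(=O)[O-].[K+]
Why: Masamune-Brooks homologation: the acyl imidazolide acylates the magnesium enolate of the malonate half ester at carbon and the acylmalonic acid loses CO2 on acidification, giving the beta-keto ester without touching the distal methyl ester.

Step 6
Reactants: 9 dimethyl 5-methyl-3-oxoheptanedioate (racemic)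
Product: 10 methyl 2-hydroxy-4-methyl-6-oxocyclohex-1-ene-1-carboxylate (enol form of methyl 4-methyl-2,6-dioxocyclohexane-1-carboxylate)
Conditions: NaOMe, MeOH, reflux; aq HCl
Reagents that add atoms: none
Why: Dieckmann condensation: the stabilized C2 enolate of the beta-keto ester adds to the C7 ester carbonyl in a 6-exo-trig closure and the acidic tricarbonyl product is held as its sodium enolate, which drives the equilibrium; closure from C6 onto C1 would need the far less populated simple ester enolate.

Step 7
Reactants: 10 methyl 2-hydroxy-4-methyl-6-oxocyclohex-1-ene-1-carboxylate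
Product: 11 methyl 2-chloro-4-methyl-6-oxocyclohex-1-ene-1-carboxylate (racemic)
Conditions: (COCl)2, cat. DMF, CH2Cl2, 0 °C to rt
Reagents that add atoms: oxalyl chloride, O=C(Cl)C(=O)Cl
Why: Vilsmeier-type activation of the enol oxygen followed by addition-elimination of chloride gives the vinylogous acid chloride, as known for 2-acylcyclohexane-1,3-diones; the two carbonyls of 10 are interchanged by tautomerism, so only one constitutional chloride can form.

Step 8
Reactants: 11 methyl 2-chloro-4-methyl-6-oxocyclohex-1-ene-1-carboxylate (racemic); 4 2-({[tert-butyl(dimethyl)silyl]oxy}methyl)-4,6-dimethoxyphenol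
Product: 12 methyl 2-[2-({[tert-butyl(dimethyl)silyl]oxy}methyl)-4,6-dimethoxyphenoxy]-4-methyl-6-oxocyclohex-1-ene-1-carboxylate (racemic)
Conditions: Cs2CO3, MeCN, 0 °C to rt (11 added to the phenoxide)
Reagents that add atoms: none
Why: Vinylic addition-elimination: the cesium phenoxide adds to C2, which is activated by both the ketone and the ester, and chloride leaves from the stabilized enolate; both ortho positions and the para position of the phenoxide are substituted, so only oxygen can attack.

Step 9
Reactants: 12 methyl 2-[2-({[tert-butyl(dimethyl)silyl]oxy}methyl)-4,6-dimethoxyphenoxy]-4-methyl-6-oxocyclohex-1-ene-1-carboxylate (racemic); 13 prenyl bromide (1-bromo-3-methylbut-2-ene)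
Product: 14 methyl trans-(4S*,5R*)-2-[2-({[tert-butyl(dimethyl)silyl]oxy}methyl)-4,6-dimethoxyphenoxy]-4-methyl-5-(3-methylbut-2-en-1-yl)-6-oxocyclohex-1-ene-1-carboxylate (racemic)
Conditions: LiN(i-Pr)2 (LDA, 1.1 equiv), THF, −78 °C (12 added to the base); then 13 (1.5 equiv), DMPU, −78 to −40 °C; aq NH4Cl
Reagents that add atoms: none
Why: Lithium diisopropylamide bound to the C6 carbonyl oxygen removes a C5 proton through a six-membered cyclic transition state, and the cross-conjugated lithium enolate C5=C6(OLi) attacks the primary allylic bromide 13 at carbon in an SN2 reaction. The closest known reaction type is the Stork-Danheiser kinetic alpha-prime alkylation of 3-alkoxycyclohex-2-enones with allylic halides. No ring is closed in this step. The new stereocentre at C5 is controlled by the C4 methyl: the electrophile adds axially to the half-chair enolate on the face away from the adjacent methyl, so the trans isomer should predominate, and a minor cis isomer is harmless because both centres are lost in step 11. The step needs deprotonation at C5 and not at C3, although the C3 protons are thermodynamically the more acidic ones (vinylogous beta-keto ester); the substrate secures this because C3 lies trans to the ester across C1=C2 and far from the s-trans C6 carbonyl, so neither carbonyl can deliver the base there, and adding 12 to a slight excess of base at −78 °C leaves no free ketone to equilibrate the enolate. C- over O-alkylation follows from the lithium counter-ion and the soft allylic bromide, and mono-alkylation from the lower kinetic acidity of the resulting C5 methine at low temperature. Ring A is not aromatic at this stage, so neither a phenol oxygen nor a nucleophilic C3 can compete for the prenyl group.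

Step 10
Reactants: 14 the trans 4-methyl-5-prenyl cyclohexenone ester (racemic)
Product: 15 methyl trans-(4S*,5R*)-6-{[tert-butyl(dimethyl)silyl]oxy}-2-[2-({[tert-butyl(dimethyl)silyl]oxy}methyl)-4,6-dimethoxyphenoxy]-4-methyl-5-(3-methylbut-2-en-1-yl)cyclohexa-1(6),2-diene-1-carboxylate (racemic; double bonds C6=C1 and C2=C3)
Conditions: TBSOTf (1.3 equiv), Et3N, CH2Cl2, −78 to 0 °C
Reagents that add atoms: tert-butyldimethylsilyl trifluoromethanesulfonate, CC(C)(C)[Si](C)(C)OS(=O)(=O)C(F)(F)F
Why: Soft enolization: after O-silylation of the C6 carbonyl the amine removes a C3 proton, the unhindered methylene whose anion is that of a vinylogous beta-keto ester, giving the linear 1-silyloxy-1,3-diene; the hindered C5 methine should be left alone and the trans relationship of C4 and C5 is untouched.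

Step 11
Reactants: 15 the silyl dienol ether (racemic)
Product: 16 methyl 6-{[tert-butyl(dimethyl)silyl]oxy}-2-[2-({[tert-butyl(dimethyl)silyl]oxy}methyl)-4,6-dimethoxyphenoxy]-4-methyl-5-(3-methylbut-2-en-1-yl)benzoate
Conditions: DDQ (1.1 equiv), 2,6-lutidine, CH2Cl2, 0 °C
Reagents that add atoms: none
Why: Dehydrogenation of a cyclohexa-1,3-diene by hydride abstraction: DDQ removes the allylic C4 hydride to give a cyclohexadienyl cation stabilized by the oxygen substituents at C2 and C6, and loss of the C5 proton gives the arene, erasing both stereocentres. The prenyl CH2 is not conjugated to the diene, and the silyl group on O6 blocks quinone-mediated chromene formation from an ortho-prenyl phenol.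

Step 12
Reactants: 16 the bis-silyl ether of the target
Product: 17 methyl 6-hydroxy-2-[2-(hydroxymethyl)-4,6-dimethoxyphenoxy]-4-methyl-5-(3-methylbut-2-en-1-yl)benzoate (CNP0583011.0)
Conditions: TBAF, AcOH, THF, 0 °C to rt
Reagents that add atoms: none
Why: Fluoride cleavage of the aryl and the benzylic silyl ether; buffering with acetic acid keeps the medium close to neutral, so the ortho-prenyl phenol should not cyclize and the methyl ester is not touched.

## Compound list

1 | 2,4-dimethoxyphenol | COc1ccc(O)c(OC)c1 | starting material
2 | 2-hydroxy-3,5-dimethoxybenzaldehyde | O=Cc1cc(OC)cc(OC)c1O | intermediate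
3 | 2-(hydroxymethyl)-4,6-dimethoxyphenol | OCc1cc(OC)cc(OC)c1O | intermediate
4 | 2-({[tert-butyl(dimethyl)silyl]oxy}methyl)-4,6-dimethoxyphenol | CC(C)(C)[Si](C)(C)OCc1cc(OC)cc(OC)c1O | intermediate
5 | 3-methylglutaric anhydride (4-methyloxane-2,6-dione) | CC1CC(=O)OC(=O)C1 | starting material
6 | 5-methoxy-3-methyl-5-oxopentanoic acid (racemic) | COC(=O)CC(C)CC(=O)O | intermediate
7 | methyl 5-(1H-imidazol-1-yl)-3-methyl-5-oxopentanoate (racemic, formed in the flask) | COC(=O)CC(C)CC(=O)n1ccnc1 | intermediate
8 | 7-methoxy-2-(methoxycarbonyl)-5-methyl-3,7-dioxoheptanoic acid (mixture of racemic diastereomers, formed in the flask) | COC(=O)CC(C)CC(=O)C(C(=O)O)C(=O)OC | intermediate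
9 | dimethyl 5-methyl-3-oxoheptanedioate (racemic) | COC(=O)CC(=O)CC(C)CC(=O)OC | intermediate
10 | methyl 2-hydroxy-4-methyl-6-oxocyclohex-1-ene-1-carboxylate (enol tautomer of the 2,6-dioxo ester) | COC(=O)C1=C(O)CC(C)CC1=O | intermediate
11 | methyl 2-chloro-4-methyl-6-oxocyclohex-1-ene-1-carboxylate (racemic) | COC(=O)C1=C(Cl)CC(C)CC1=O | intermediate
12 | methyl 2-[2-({[tert-butyl(dimethyl)silyl]oxy}methyl)-4,6-dimethoxyphenoxy]-4-methyl-6-oxocyclohex-1-ene-1-carboxylate (racemic) | COC(=O)C1=C(Oc2c(CO[Si](C)(C)C(C)(C)C)cc(OC)cc2OC)CC(C)CC1=O | intermediate
13 | prenyl bromide (1-bromo-3-methylbut-2-ene) | CC(C)=CCBr | starting material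
14 | methyl trans-(4S*,5R*)-2-[2-({[tert-butyl(dimethyl)silyl]oxy}methyl)-4,6-dimethoxyphenoxy]-4-methyl-5-(3-methylbut-2-en-1-yl)-6-oxocyclohex-1-ene-1-carboxylate (racemic, one enantiomer drawn) | COC(=O)C1=C(Oc2c(CO[Si](C)(C)C(C)(C)C)cc(OC)cc2OC)C[C@H](C)[C@@H](CC=C(C)C)C1=O | intermediate
15 | methyl trans-(4S*,5R*)-6-{[tert-butyl(dimethyl)silyl]oxy}-2-[2-({[tert-butyl(dimethyl)silyl]oxy}methyl)-4,6-dimethoxyphenoxy]-4-methyl-5-(3-methylbut-2-en-1-yl)cyclohexa-1(6),2-diene-1-carboxylate (racemic, one enantiomer drawn) | COC(=O)C1=C(O[Si](C)(C)C(C)(C)C)[C@H](CC=C(C)C)[C@@H](C)C=C1Oc1c(CO[Si](C)(C)C(C)(C)C)cc(OC)cc1OC | intermediate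
16 | methyl 6-{[tert-butyl(dimethyl)silyl]oxy}-2-[2-({[tert-butyl(dimethyl)silyl]oxy}methyl)-4,6-dimethoxyphenoxy]-4-methyl-5-(3-methylbut-2-en-1-yl)benzoate | COC(=O)c1c(Oc2c(CO[Si](C)(C)C(C)(C)C)cc(OC)cc2OC)cc(C)c(CC=C(C)C)c1O[Si](C)(C)C(C)(C)C | intermediate
17 | methyl 6-hydroxy-2-[2-(hydroxymethyl)-4,6-dimethoxyphenoxy]-4-methyl-5-(3-methylbut-2-en-1-yl)benzoate | COC(=O)c1c(Oc2c(CO)cc(OC)cc2OC)cc(C)c(CC=C(C)C)c1O | target

## Step count and least certain steps

Total step count: 12. Longest linear sequence: 9 steps (5 to 17, steps 4 to 12). The ring B branch (steps 1 to 3) joins at step 8.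

Step 9 (key step).
- Risk: the base may remove the thermodynamically more acidic C3 proton instead of the C5 proton, or the C5 enolate may be quenched by proton transfer from already alkylated product before it meets the bromide. Either would lead to alkylation at C1 or C3, stalled conversion or double alkylation. Amide addition at the electrophilic C2 with loss of the aryloxide is a further possibility.
- Fallback: the prenyl group would be introduced one stage earlier, on the symmetrical tricarbonyl compound 10, where the two methylene groups next to the carbonyls are equivalent. With 2.2 equiv LiN(i-Pr)2 in THF/DMPU at −78 to −20 °C, 10 is converted into its dianion, which 13 alkylates at the terminal carbanion to give methyl trans-2-hydroxy-4-methyl-5-(3-methylbut-2-en-1-yl)-6-oxocyclohex-1-ene-1-carboxylate F1. Oxalyl chloride with catalytic DMF then chlorinates the less hindered enol carbon, the one remote from the prenyl group, to give the chloride F2, and F2 is coupled with 4 under the conditions of step 8 to come back at 14. The price is that the chlorination must distinguish the two carbonyls, so a regioisomeric chloride might have to be separated.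

Step 10.
- Risk: enolization toward C5 instead of C3 would give the cross-conjugated silyl dienol ether, in which the prenyl CH2 becomes allylic to the diene and could lose hydride in step 11.
- Fallback: the silyl dienol ether is bypassed. From 14, DBU (2.2 equiv) and BrCCl3 (1.0 equiv) in CH2Cl2 at 0 °C are used: the amidine can only form the vinylogous beta-keto ester enolate by C3-H removal, this is brominated at C1 or C3, and either bromide can lose HBr only through the ring C4-H because C2 carries no hydrogen. Both paths converge after tautomerization on the phenol methyl 2-[2-({[tert-butyl(dimethyl)silyl]oxy}methyl)-4,6-dimethoxyphenoxy]-6-hydroxy-4-methyl-5-(3-methylbut-2-en-1-yl)benzoate F3, and TBAF/AcOH then gives 17.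

Step 11.
- Risk: over-oxidation by further hydride abstraction at the prenyl CH2, which becomes benzylic and allylic once ring A is aromatic, or at the ring B benzylic ether; also acid-induced loss of the aryl silyl group, which would expose the ortho-prenyl phenol to chromene formation.
- Fallback: hydride abstraction is replaced by selenoxide chemistry at C3. From 15, PhSeCl in CH2Cl2 at −78 °C attacks the gamma-carbon C3 anti to the C4 methyl and gives the C3 selenide F4. Oxidation with H2O2 and pyridine at 0 °C and syn elimination of the selenoxide, possible only toward C4-H, gives after tautomerization the phenol F3, which is desilylated as in step 12 to come back at 17.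

Step 8.
- Risk: slow addition of the di-ortho-substituted phenoxide, hydrolysis of the vinylogous acid chloride, or oxygen-to-oxygen silyl migration in the phenoxide so that the benzylic alkoxide becomes the nucleophile.
- Fallback: the ether is formed before the benzylic oxygen exists. From 11 and the aldehyde 2 (Cs2CO3, MeCN) the formyl aryl ether F5 is made. NaBH(OAc)3 in THF at rt reduces only the aryl aldehyde to give the benzylic alcohol F6, and TBSCl with imidazole in CH2Cl2 silylates it to come back at 12.

Step 3.
- Risk: silylation at the phenol oxygen or at both oxygens instead of the benzylic hydroxyl alone.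
- Fallback: both oxygens are silylated on purpose and the phenol is unmasked selectively. From 3, TBSCl (2.5 equiv) and imidazole in DMF give the bis-silyl ether F7, and K2CO3 in MeOH at rt cleaves only the aryl silyl ether to come back at 4.

## Further compounds

F1 | step 9 | methyl trans-2-hydroxy-4-methyl-5-(3-methylbut-2-en-1-yl)-6-oxocyclohex-1-ene-1-carboxylate (racemic, enol form) | COC(=O)C1=C(O)C[C@H](C)[C@@H](CC=C(C)C)C1=O
F2 | step 9 | methyl trans-2-chloro-4-methyl-5-(3-methylbut-2-en-1-yl)-6-oxocyclohex-1-ene-1-carboxylate (racemic) | COC(=O)C1=C(Cl)C[C@H](C)[C@@H](CC=C(C)C)C1=O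
F3 | step 10 | methyl 2-[2-({[tert-butyl(dimethyl)silyl]oxy}methyl)-4,6-dimethoxyphenoxy]-6-hydroxy-4-methyl-5-(3-methylbut-2-en-1-yl)benzoate | COC(=O)c1c(Oc2c(CO[Si](C)(C)C(C)(C)C)cc(OC)cc2OC)cc(C)c(CC=C(C)C)c1O
F4 | step 11 | methyl 2-[2-({[tert-butyl(dimethyl)silyl]oxy}methyl)-4,6-dimethoxyphenoxy]-4-methyl-5-(3-methylbut-2-en-1-yl)-6-oxo-3-(phenylselanyl)cyclohex-1-ene-1-carboxylate (racemic; selenium trans to the C4 methyl, C4 and C5 trans) | COC(=O)C1=C(Oc2c(CO[Si](C)(C)C(C)(C)C)cc(OC)cc2OC)[C@@H]([Se]c2ccccc2)[C@H](C)[C@@H](CC=C(C)C)C1=O
F5 | step 8 | methyl 2-(2-formyl-4,6-dimethoxyphenoxy)-4-methyl-6-oxocyclohex-1-ene-1-carboxylate (racemic) | COC(=O)C1=C(Oc2c(C=O)cc(OC)cc2OC)CC(C)CC1=O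
F6 | step 8 | methyl 2-[2-(hydroxymethyl)-4,6-dimethoxyphenoxy]-4-methyl-6-oxocyclohex-1-ene-1-carboxylate (racemic) | COC(=O)C1=C(Oc2c(CO)cc(OC)cc2OC)CC(C)CC1=O
F7 | step 3 | tert-butyl({2-[(tert-butyldimethylsilyl)oxy]-3,5-dimethoxyphenyl}methoxy)dimethylsilane | CC(C)(C)[Si](C)(C)OCc1cc(OC)cc(OC)c1O[Si](C)(C)C(C)(C)C
A1 | alternative 1 | 4-(methoxymethoxy)-6-methyl-5-(3-methylbut-2-en-1-yl)-1-benzofuran-3(2H)-one | O=C1COc2cc(C)c(CC=C(C)C)c(OCOC)c12
A2 | alternative 1 | 6-{[tert-butyl(dimethyl)silyl]oxy}-1-methoxyhexa-1,4-diyn-3-one | COC#CC(=O)C#CCO[Si](C)(C)C(C)(C)C
A3 | alternative 1 | 2'-({[tert-butyl(dimethyl)silyl]oxy}methyl)-6'-methoxy-4-(methoxymethoxy)-6-methyl-5-(3-methylbut-2-en-1-yl)-3H-spiro[1-benzofuran-2,1'-cyclohexa-2',5'-diene]-3,4'-dione (racemic) | O=C1c2c(OCOC)c(CC=C(C)C)c(C)cc2OC12C(CO[Si](C)(C)C(C)(C)C)=CC(=O)C=C2OC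
A4 | alternative 2 | methyl 2-[(2-hydroxy-3,5-dimethoxybenzoyl)oxy]-6-(methoxymethoxy)-4-methyl-5-(3-methylbut-2-en-1-yl)benzoate | COC(=O)c1c(OC(=O)c2cc(OC)cc(OC)c2O)cc(C)c(CC=C(C)C)c1OCOC
A5 | alternative 2 | 2-[2-(methoxycarbonyl)-3-(methoxymethoxy)-5-methyl-4-(3-methylbut-2-en-1-yl)phenoxy]-3,5-dimethoxybenzoic acid | COC(=O)c1c(Oc2c(C(=O)O)cc(OC)cc2OC)cc(C)c(CC=C(C)C)c1OCOC
A6 | alternative 3 | 3-methyl-4-(3-methylbut-2-en-1-yl)cyclobut-2-en-1-one (racemic) | O=C1C=C(C)C1CC=C(C)C
A7 | alternative 3 | tert-butyl{[2-(ethynyloxy)-3,5-dimethoxyphenyl]methoxy}dimethylsilane | C#COc1c(CO[Si](C)(C)C(C)(C)C)cc(OC)cc1OC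
A8 | alternative 3 | 3-[2-({[tert-butyl(dimethyl)silyl]oxy}methyl)-4,6-dimethoxyphenoxy]-5-methyl-6-(3-methylbut-2-en-1-yl)phenol | Oc1cc(Oc2c(CO[Si](C)(C)C(C)(C)C)cc(OC)cc2OC)cc(C)c1CC=C(C)C
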